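## Retrosynthetic overview

1. Atom labels: ring C1 (carbinol carbon) to C6, with C4 = CMeBr and C5 = CHCl; side chain C7 (the C=CH2 carbon) to C10 (CHOH). End game: target ⇐ bis-silyl ether 21 ⇐ ketone 20 (C7=O → C7=CH2) ⇐ ring N-methoxy-N-methylamide 13 + side-chain Grignard reagent 19 (C7–C8 bond; C10 set by a CBS reduction).
2. Ring halogens: 13 ⇐ bromo chloro acid 10 ⇐ chlorolactone 9 ⇐ hydroxy acid 8. The C7 carboxyl puts its oxygen on C4 anti to Cl+ arriving at C5, then C4–O is exchanged for C4–Br with retention.
3. Ring: 8 ⇐ spiro adduct 7 ⇐ isoprene + (2R)-2-tert-butyl-5-methylidene-1,3-dioxolan-4-one (from (R)-lactic acid). One [4+2] cycloaddition forms C1–C6 and C2–C3, closes the only carbocycle and sets C1. Ring order: dioxolanone (temporary) → cyclohexene → bridged δ-lactone (temporary).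
4. Enabling feature: in ring C1–C6 the oxygenated quaternary C1 stands 1,4 to the methyl-bearing C4, and C4/C5 carry vicinal trans halogens. The ring is therefore a masked 1-methylcyclohexene (C4=C5), i.e. an isoprene adduct, and C1 with its oxygen and the sp2 carbon C7 maps onto an α-oxygenated acrylic dienophile.

Key step: step 3

Remark: 3-chloro-N-methoxy-N-methylpropanamide (14) and isopropenylmagnesium bromide (15, THF solution) are taken as purchasable. The labels C1–C10 are those defined in the overview; locants inside compound names follow the usual nomenclature and may differ.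

## Route

Step 1
Reactants: 1 (R)-lactic acid; 2 pivalaldehyde
Product: 3 (2R,5R)-2-tert-butyl-5-methyl-1,3-dioxolan-4-one
Conditions: TsOH·H2O (cat.), H2SO4 (cat.), pentane, reflux, Dean–Stark; recrystallisation from pentane at −78 °C
Reagents that add atoms: none
Why: Acid-catalysed acetalisation of the α-hydroxy acid should give the dioxolanone, the cis isomer (tert-butyl and methyl on the same face) being the thermodynamically preferred acetal and purified by crystallisation, so that the lactic acid stereocentre is copied onto the acetal carbon (R).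

Step 2
Reactants: 3 (2R,5R)-2-tert-butyl-5-methyl-1,3-dioxolan-4-one
Product: 5 (2R)-2-tert-butyl-5-methylidene-1,3-dioxolan-4-one, via bromodioxolanone 4 (not isolated)
Conditions: NBS, AIBN (cat.), CCl4 (or PhCF3), reflux; filter; Et3N, Et2O, 0 °C → rt
Reagents that add atoms: none
Why: Wohl–Ziegler-type radical bromination at the captodatively stabilised C5–H followed by E2 dehydrobromination should give the exocyclic α-oxy acrylate, the acetal stereocentre staying untouched.

Step 3
Reactants: 5 (2R)-2-tert-butyl-5-methylidene-1,3-dioxolan-4-one; 6 isoprene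
Product: 7 (2R,5S)-2-tert-butyl-8-methyl-1,3-dioxaspiro[4.5]dec-7-en-4-one
Conditions: isoprene (8 equiv), BHT (cat.), toluene, 85 °C, sealed tube
Reagents that add atoms: none
Why: A thermal, concerted but asynchronous normal-electron-demand [4+2] cycloaddition joins the HOMO of isoprene to the LUMO of the captodative α-oxy acrylate 5 and forms C1–C6 and C2–C3 in one suprafacial event. The closest known reaction type is the Diels–Alder reaction of 2-substituted acrylates, in particular of 5-methylidene-1,3-dioxolan-4-ones, with cyclic and acyclic 1,3-dienes. The six-membered carbocycle is closed intermolecularly in the [4+2] mode, spiro to the existing dioxolanone, and no other ring is formed. The only new stereocentre, the spiro carbon (C1 of the target), is controlled by the acetal tert-butyl group: the diene should add to the face of the exocyclic alkene opposite to it, which for the (2R)-acetal gives the (5S) adduct, and endo/exo orientation is immaterial because isoprene carries no terminal substituent. The step needs para regioselectivity (C1 opposite the methyl-bearing C4) and π-facial selectivity: the first is secured by the match of the larger HOMO coefficient at the CH2 terminus next to the methyl-bearing carbon of isoprene with the larger LUMO coefficient at the unsubstituted CH2 of 5, the second by the tert-butyl group on the otherwise flat five-membered ring. Any meta adduct carried along should be removable at lactone 9, because its acid can only close to a constitutionally different bicyclo[3.2.1] lactone.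

Step 4
Reactants: 7 (2R,5S)-2-tert-butyl-8-methyl-1,3-dioxaspiro[4.5]dec-7-en-4-one
Product: 8 (1S)-1-hydroxy-4-methylcyclohex-3-ene-1-carboxylic acid
Conditions: LiOH·H2O, THF/H2O, rt; then 1 M HCl to pH 2
Reagents that add atoms: lithium hydroxide, [Li+].[OH-]
Why: Saponification of the acylal lactone should release pivalaldehyde and the free α-hydroxy acid without touching the quaternary stereocentre, which has no enolisable hydrogen.

Step 5
Reactants: 8 (1S)-1-hydroxy-4-methylcyclohex-3-ene-1-carboxylic acid
Product: 9 (1S,4S,6S)-6-chloro-4-hydroxy-1-methyl-2-oxabicyclo[2.2.2]octan-3-one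
Conditions: NCS, 1,4-diazabicyclo[2.2.2]octane (DABCO, 10 mol%), CH2Cl2, −20 → 0 °C
Reagents that add atoms: N-chlorosuccinimide, O=C1CCC(=O)N1Cl
Why: Chlorolactonisation (halolactonisation): the amine-activated N-chloro reagent should deliver Cl+ to C5 while the carboxyl group on the opposite face closes onto the tertiary C4 in the Markovnikov sense, as in cineole-type cyclisations of 4-substituted 1-methylcyclohexenes, so that anti addition across C4=C5 under control of the C1 stereocentre places the C4–O bond on the carboxyl face and the C5–Cl bond on the other face (1S and 6S in the lactone).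

Step 6
Reactants: 9 (1S,4S,6S)-6-chloro-4-hydroxy-1-methyl-2-oxabicyclo[2.2.2]octan-3-one
Product: 10 (1S,3S,4S)-4-bromo-3-chloro-1-hydroxy-4-methylcyclohexane-1-carboxylic acid
Conditions: BBr3, CH2Cl2, −78 → 0 °C; then H2O, 0 °C
Reagents that add atoms: boron tribromide, BrB(Br)Br
Why: Lewis acid-mediated alkyl–oxygen cleavage of a tertiary ester (the reaction type that cleaves tert-butyl esters): the boron-bound carboxylate should leave C4 with assistance by the anti-periplanar C5–Cl bond and bromide should return to the same face (ion-pair collapse or opening of the chloronium ion at the tertiary carbon), giving the tertiary bromide trans-diaxial to chlorine with retention at C4, while the C1 carbinol α to the carbonyl cannot ionise.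

Step 7
Reactants: 10 (1S,3S,4S)-4-bromo-3-chloro-1-hydroxy-4-methylcyclohexane-1-carboxylic acid; 11 N,O-dimethylhydroxylamine hydrochloride
Product: 12 (1S,3S,4S)-4-bromo-3-chloro-1-hydroxy-N-methoxy-N,4-dimethylcyclohexane-1-carboxamide
Conditions: EDC·HCl, HOBt, N-methylmorpholine, CH2Cl2, 0 °C → rt
Reagents that add atoms: none
Why: Carbodiimide/HOBt amide coupling of the α-hydroxy acid with the amine salt should give the N-methoxy-N-methylamide under conditions too weakly basic and too non-ionising to disturb the tertiary bromide, and no stereocentre is involved.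

Step 8
Reactants: 12 (1S,3S,4S)-4-bromo-3-chloro-1-hydroxy-N-methoxy-N,4-dimethylcyclohexane-1-carboxamide
Product: 13 (1S,3S,4S)-4-bromo-3-chloro-N-methoxy-N,4-dimethyl-1-[(triethylsilyl)oxy]cyclohexane-1-carboxamide
Conditions: TESOTf, 2,6-lutidine, CH2Cl2, −78 → 0 °C
Reagents that add atoms: triethylsilyl trifluoromethanesulfonate, CC[Si](CC)(CC)OS(=O)(=O)C(F)(F)F
Why: Silyl triflate/lutidine silylation should protect the hindered tertiary carbinol so that it quenches neither the Grignard reagent of step 12 nor the titanium methylidene of step 13, and no stereocentre is touched.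

Step 9
Reactants: 14 3-chloro-N-methoxy-N-methylpropanamide; 15 isopropenylmagnesium bromide
Product: 16 5-chloro-2-methylpent-1-en-3-one
Conditions: THF, −10 → 0 °C; cold 1 M HCl
Reagents that add atoms: none
Why: Acylation of the alkenyl Grignard reagent by the N-methoxy-N-methylamide should stop at the chelated tetrahedral intermediate, so that the β-chloro α-methyl enone is released only on acidic quench and cannot suffer over-addition or conjugate addition.

Step 10
Reactants: 16 5-chloro-2-methylpent-1-en-3-one
Product: 17 (3R)-5-chloro-2-methylpent-1-en-3-ol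
Conditions: (S)-Me-CBS [(3aS)-1-methyl-3,3-diphenyltetrahydro-1H,3H-pyrrolo[1,2-c][1,3,2]oxazaborole, 15 mol%], catecholborane, toluene, −78 °C; then MeOH
Reagents that add atoms: none
Why: CBS reduction: the oxazaborolidine–borane complex should bind the ketone with the larger isopropenyl group away from the catalyst and deliver hydride to one face, so that the (S)-catalyst gives the (R)-allylic alcohol (alkenyl = large, CH2CH2Cl = small), while catecholborane at −78 °C leaves the 1,1-disubstituted alkene and the chloride alone.

Step 11
Reactants: 17 (3R)-5-chloro-2-methylpent-1-en-3-ol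
Product: 18 triethyl{[(3R)-5-chloro-2-methylpent-1-en-3-yl]oxy}silane
Conditions: TESCl, imidazole, CH2Cl2, 0 °C → rt
Reagents that add atoms: chlorotriethylsilane, CC[Si](Cl)(CC)CC
Why: Standard silylation of the secondary allylic alcohol removes the acidic proton before the Grignard reagent is made, and the stereocentre is not involved.

Step 12
Reactants: 18 triethyl{[(3R)-5-chloro-2-methylpent-1-en-3-yl]oxy}silane; 13 (1S,3S,4S)-4-bromo-3-chloro-N-methoxy-N,4-dimethyl-1-[(triethylsilyl)oxy]cyclohexane-1-carboxamide
Product: 20 (4R)-1-{(1S,3S,4S)-4-bromo-3-chloro-4-methyl-1-[(triethylsilyl)oxy]cyclohexyl}-5-methyl-4-[(triethylsilyl)oxy]hex-5-en-1-one, via alkylmagnesium chloride 19 (not isolated)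
Conditions: Mg turnings, I2 (cat.), THF, 60 °C; then 13, THF, 0 °C → rt; aq. NH4Cl
Reagents that add atoms: none
Why: Magnesium insertion into the primary chloride should give a γ-silyloxy Grignard reagent (no β-leaving group) that acylates the N-methoxy-N-methylamide once via the stable chelate, as known for α-silyloxy-α,α-disubstituted amides of this type, while a primary alkylmagnesium halide should neither exchange with nor readily dehydrohalogenate the tertiary bromide at 0 °C to rt, and both preset stereocentres are carried through.

Step 13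
Reactants: 20 (4R)-1-{(1S,3S,4S)-4-bromo-3-chloro-4-methyl-1-[(triethylsilyl)oxy]cyclohexyl}-5-methyl-4-[(triethylsilyl)oxy]hex-5-en-1-one
Product: 21 (5R)-2-{(1S,3S,4S)-4-bromo-3-chloro-4-methyl-1-[(triethylsilyl)oxy]cyclohexyl}-6-methyl-5-[(triethylsilyl)oxy]hepta-1,6-diene
Conditions: Cp2Ti(μ-Cl)(μ-CH2)AlMe2, pyridine (cat.), THF/toluene, −40 °C → rt; then aq. NaHCO3
Reagents that add atoms: Tebbe reagent Cp2Ti(μ-Cl)(μ-CH2)AlMe2, C[Al](C)C[Ti](Cl)(C1C=CC=C1)C1C=CC=C1
Why: Tebbe methylenation: the non-basic titanium methylidene should convert the hindered, enolisable α-oxy ketone into the 1,1-disubstituted alkene via an oxatitanacyclobutane, and a tetravalent titanium reagent neither reduces the vicinal dihalide nor eliminates HBr as a phosphorus ylide or a zinc-based reagent could.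

Step 14
Reactants: 21 (5R)-2-{(1S,3S,4S)-4-bromo-3-chloro-4-methyl-1-[(triethylsilyl)oxy]cyclohexyl}-6-methyl-5-[(triethylsilyl)oxy]hepta-1,6-diene
Product: 22 (1S,3S,4S)-4-bromo-3-chloro-1-[(5R)-5-hydroxy-6-methylhepta-1,6-dien-2-yl]-4-methylcyclohexan-1-ol
Conditions: HF·pyridine, pyridine, THF, 0 °C → rt
Reagents that add atoms: none
Why: Fluoride-mediated cleavage of both triethylsilyl ethers under buffered, weakly acidic conditions (driven by the Si–F bond) should free the tertiary and the secondary allylic alcohol without ionising them or eliminating the tertiary bromide, giving the target with all four stereocentres as set.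

## Compound list

1 | (R)-lactic acid | C[C@@H](O)C(=O)O | starting material
2 | pivalaldehyde | CC(C)(C)C=O | starting material
3 | (2R,5R)-2-tert-butyl-5-methyl-1,3-dioxolan-4-one | C[C@H]1O[C@@H](C(C)(C)C)OC1=O | intermediate
4 | (2S,5S)-5-bromo-2-tert-butyl-5-methyl-1,3-dioxolan-4-one (bromine trans to tert-butyl) | C[C@@]1(Br)O[C@@H](C(C)(C)C)OC1=O | intermediate
5 | (2R)-2-tert-butyl-5-methylidene-1,3-dioxolan-4-one | C=C1O[C@@H](C(C)(C)C)OC1=O | intermediate
6 | isoprene | C=CC(C)=C | starting material
7 | (2R,5S)-2-tert-butyl-8-methyl-1,3-dioxaspiro[4.5]dec-7-en-4-one | CC1=CC[C@]2(CC1)O[C@@H](C(C)(C)C)OC2=O | intermediate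
8 | (1S)-1-hydroxy-4-methylcyclohex-3-ene-1-carboxylic acid | CC1=CC[C@@](O)(CC1)C(=O)O | intermediate
9 | (1S,4S,6S)-6-chloro-4-hydroxy-1-methyl-2-oxabicyclo[2.2.2]octan-3-one | C[C@]12CC[C@](O)(C[C@@H]1Cl)C(=O)O2 | intermediate
10 | (1S,3S,4S)-4-bromo-3-chloro-1-hydroxy-4-methylcyclohexane-1-carboxylic acid | OC(=O)[C@]1(O)CC[C@](C)(Br)[C@@H](Cl)C1 | intermediate
11 | N,O-dimethylhydroxylamine hydrochloride | CNOC.Cl | starting material
12 | (1S,3S,4S)-4-bromo-3-chloro-1-hydroxy-N-methoxy-N,4-dimethylcyclohexane-1-carboxamide | CON(C)C(=O)[C@]1(O)CC[C@](C)(Br)[C@@H](Cl)C1 | intermediate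
13 | (1S,3S,4S)-4-bromo-3-chloro-N-methoxy-N,4-dimethyl-1-[(triethylsilyl)oxy]cyclohexane-1-carboxamide | CON(C)C(=O)[C@]1(O[Si](CC)(CC)CC)CC[C@](C)(Br)[C@@H](Cl)C1 | intermediate
14 | 3-chloro-N-methoxy-N-methylpropanamide | CON(C)C(=O)CCCl | starting material
15 | isopropenylmagnesium bromide | CC(=C)[Mg]Br | starting material
16 | 5-chloro-2-methylpent-1-en-3-one | CC(=C)C(=O)CCCl | intermediate
17 | (3R)-5-chloro-2-methylpent-1-en-3-ol | C=C(C)[C@H](O)CCCl | intermediate
18 | triethyl{[(3R)-5-chloro-2-methylpent-1-en-3-yl]oxy}silane | C=C(C)[C@H](O[Si](CC)(CC)CC)CCCl | intermediate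
19 | {(3R)-4-methyl-3-[(triethylsilyl)oxy]pent-4-en-1-yl}magnesium chloride | C=C(C)[C@H](O[Si](CC)(CC)CC)CC[Mg]Cl | intermediate
20 | (4R)-1-{(1S,3S,4S)-4-bromo-3-chloro-4-methyl-1-[(triethylsilyl)oxy]cyclohexyl}-5-methyl-4-[(triethylsilyl)oxy]hex-5-en-1-one | C=C(C)[C@H](O[Si](CC)(CC)CC)CCC(=O)[C@]1(O[Si](CC)(CC)CC)CC[C@](C)(Br)[C@@H](Cl)C1 | intermediate
21 | (5R)-2-{(1S,3S,4S)-4-bromo-3-chloro-4-methyl-1-[(triethylsilyl)oxy]cyclohexyl}-6-methyl-5-[(triethylsilyl)oxy]hepta-1,6-diene | C=C(C)[C@H](O[Si](CC)(CC)CC)CCC(=C)[C@]1(O[Si](CC)(CC)CC)CC[C@](C)(Br)[C@@H](Cl)C1 | intermediate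
22 | (1S,3S,4S)-4-bromo-3-chloro-1-[(5R)-5-hydroxy-6-methylhepta-1,6-dien-2-yl]-4-methylcyclohexan-1-ol | C=C(C)[C@H](O)CCC(=C)[C@]1(O)CC[C@](C)(Br)[C@@H](Cl)C1 | target

## Step count and risks

Total step count: 14. Longest linear sequence: 11 steps (steps 1–8 and 12–14); the side chain takes steps 9–11.

The three steps most likely to fail:

Step 5 (chlorolactonisation). What may go wrong: loss of a proton from the β-chloro cation (ene-type allylic chlorination) instead of ring closure; closure onto C5 to a γ-lactone with a tertiary chloride; capture of the cation by the C1 hydroxyl; or oxidative decarboxylation of the α-hydroxy acid by the N-chloro reagent. The fallback sets out from 8 and comes back at 9, and it replaces electrophilic chlorine by nucleophilic chloride. Acid 8 is iodolactonised (I2, KI, NaHCO3, THF/H2O, 0 °C) to (1S,4S,6S)-4-hydroxy-6-iodo-1-methyl-2-oxabicyclo[2.2.2]octan-3-one F1; should the γ-regioisomer form instead, it leads to the same epoxide. K2CO3 in MeOH opens the lactone and the freed alkoxide displaces iodide, which should give methyl (1R,3S,6S)-3-hydroxy-6-methyl-7-oxabicyclo[4.1.0]heptane-3-carboxylate F2, with the epoxide on the carboxyl face. LiCl/AcOH in THF should open F2 by SN2 attack of chloride at the secondary carbon C5 (trans-diaxial opening) to methyl (1S,3S,4S)-3-chloro-1,4-dihydroxy-4-methylcyclohexane-1-carboxylate F3. TsOH (cat.) in toluene at reflux then lactonises F3 to 9 with loss of methanol.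

Step 6 (C4–O to C4–Br exchange). What may go wrong: slow ionisation of the β-chloro-deactivated tertiary C–O bond, loss of HBr to alkenes under the Lewis acid, erosion of configuration at C4, or re-closure of the carboxylate onto C4 during work-up. The fallback sets out from 9 and comes back at 12, so it also bypasses step 7. It moves the exchange from the bridged lactone to a free tertiary carbinol and never places a carboxylate next to the tertiary bromide. Lactone 9 is opened with MeOH/HCl (cat.) to the chlorohydrin ester F3 of the first fallback. Its tertiary hydroxyl is substituted with Me3SiBr (CH2Cl2, −20 °C), a classical substitution of a trans-β-chloro tertiary alcohol with anchimeric assistance and ion-pair return, which should give methyl (1S,3S,4S)-4-bromo-3-chloro-1-hydroxy-4-methylcyclohexane-1-carboxylate F4. F4 is then converted directly into 12 with 11 and i-PrMgCl (THF, −20 °C).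

Step 12 (ketone formation). What may go wrong: slow addition to the neopentyl-type amide, so that base-type pathways (dehydrobromination of the tertiary bromide, loss of formaldehyde from the N–OMe group) consume the Grignard reagent. The fallback sets out from 13 and comes back at 20, and it replaces acylation by the much faster addition to an aldehyde. Amide 13 is reduced with i-Bu2AlH (CH2Cl2, −78 °C) to (1S,3S,4S)-4-bromo-3-chloro-4-methyl-1-[(triethylsilyl)oxy]cyclohexane-1-carbaldehyde F5. Grignard reagent 19 is added at −78 °C to give (4R)-1-{(1S,3S,4S)-4-bromo-3-chloro-4-methyl-1-[(triethylsilyl)oxy]cyclohexyl}-5-methyl-4-[(triethylsilyl)oxy]hex-5-en-1-ol F6 as a mixture of epimers at the new carbinol carbon. Dess–Martin oxidation (CH2Cl2, NaHCO3, rt) converts both epimers into 20.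

Further compounds
F1 | step 5 | (1S,4S,6S)-4-hydroxy-6-iodo-1-methyl-2-oxabicyclo[2.2.2]octan-3-one | C[C@]12CC[C@](O)(C[C@@H]1I)C(=O)O2
F2 | step 5 | methyl (1R,3S,6S)-3-hydroxy-6-methyl-7-oxabicyclo[4.1.0]heptane-3-carboxylate | COC(=O)[C@]1(O)CC[C@]2(C)O[C@@H]2C1
F3 | step 5 | methyl (1S,3S,4S)-3-chloro-1,4-dihydroxy-4-methylcyclohexane-1-carboxylate | COC(=O)[C@]1(O)CC[C@](C)(O)[C@@H](Cl)C1
F4 | step 6 | methyl (1S,3S,4S)-4-bromo-3-chloro-1-hydroxy-4-methylcyclohexane-1-carboxylate | COC(=O)[C@]1(O)CC[C@](C)(Br)[C@@H](Cl)C1
F5 | step 12 | (1S,3S,4S)-4-bromo-3-chloro-4-methyl-1-[(triethylsilyl)oxy]cyclohexane-1-carbaldehyde | O=C[C@]1(O[Si](CC)(CC)CC)CC[C@](C)(Br)[C@@H](Cl)C1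
F6 | step 12 | (4R)-1-{(1S,3S,4S)-4-bromo-3-chloro-4-methyl-1-[(triethylsilyl)oxy]cyclohexyl}-5-methyl-4-[(triethylsilyl)oxy]hex-5-en-1-ol (both epimers at C1 of the chain) | C=C(C)[C@H](O[Si](CC)(CC)CC)CCC(O)[C@]1(O[Si](CC)(CC)CC)CC[C@](C)(Br)[C@@H](Cl)C1
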